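**Retrosynthetic overview**
- The hydroperoxide comes last, from a Schenck ene reaction on a skipped-diene side chain; that side chain is set by palladium/formate hydrogenolysis of a tertiary allylic carbonate made on the ring-A ketone.
- Ring B (the cyclopentenone, formed second) comes from a gold-catalysed Rautenstrauch rearrangement of an enynyl pivalate: chirality transfer sets the methyl-bearing centre and kinetic protonation sets the neighbouring centre cis.
- The inter-ring C–C bond comes from conjugate alkynylation of the ring-A enone, anti to the tertiary silyl ether.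
- Ring A (formed first; its five carbons, the tertiary OH and the CH2O carbon) comes from the Piancatelli rearrangement of aromatic, C2v-symmetric 2,5-bis(hydroxymethyl)furan 1, followed by a lipase resolution that also installs the acetate.

Assumption: the lipase of step 2 acetylates the (R)-diol faster, and in the gold step the new C–C bond forms anti to the departing C–O bond, which makes the (R)-pivalate the required enantiomer.

**Step 1**
Reactants: 1 2,5-bis(hydroxymethyl)furan
Product: 2 4-hydroxy-4-(hydroxymethyl)cyclopent-2-en-1-one (racemic)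
Conditions: H2O (0.05 M), 180 °C, sealed vessel (microwave), 40 min
Reagents that add atoms: water, O
Why: Piancatelli rearrangement — one of the two equivalent CH2OH groups ionizes, water adds at the far furan α-carbon, the ring opens and a conrotatory 4π-electrocyclization closes ring A, so the symmetric aromatic diol becomes the enone whose quaternary carbinol carbon (racemic) already carries the OH and CH2OH of the target.

**Step 2**
Reactants: 2 4-hydroxy-4-(hydroxymethyl)cyclopent-2-en-1-one (racemic)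
Product: 3 [(1R)-1-hydroxy-4-oxocyclopent-2-en-1-yl]methyl acetate
Conditions: vinyl acetate, Burkholderia cepacia lipase (Amano PS), t-BuOMe, 30 °C, to about 45% conversion
Reagents that add atoms: vinyl acetate, CC(=O)OC=C
Why: Lipase-catalysed kinetic resolution by irreversible acyl transfer to the primary hydroxyl — the enzyme reads the adjacent quaternary centre, so the (R)-enantiomer is acetylated (fixing the absolute configuration of ring A and installing the acetate of the target) while the (S)-diol stays behind and is removed by chromatography.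

**Step 3**
Reactants: 3 [(1R)-1-hydroxy-4-oxocyclopent-2-en-1-yl]methyl acetate
Product: 4 [(1R)-4-oxo-1-(triethylsilyloxy)cyclopent-2-en-1-yl]methyl acetate
Conditions: Et3SiOTf, 2,6-lutidine, CH2Cl2, –78 to 0 °C
Reagents that add atoms: triethylsilyl trifluoromethanesulfonate, CC[Si](CC)(CC)OS(=O)(=O)C(F)(F)F
Why: Silylation of the hindered tertiary alcohol with a silyl triflate touches no stereocentre and supplies the bulky OSiEt3 group that shields one enone face in step 7.

**Step 4**
Reactants: 5 (E)-but-2-enal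
Product: 6 (E)-hex-4-en-1-yn-3-ol (racemic)
Conditions: HC≡CMgBr, THF, 0 °C; NH4Cl (aq)
Reagents that add atoms: ethynylmagnesium bromide, C#C[Mg]Br
Why: Grignard 1,2-addition of the alkynyl reagent to the enal gives the racemic propargylic allylic alcohol with the E-alkene untouched.

**Step 5**
Reactants: 6 (E)-hex-4-en-1-yn-3-ol (racemic)
Product: 7 (3R,4E)-hex-4-en-1-yn-3-ol
Conditions: vinyl acetate, Candida antarctica lipase B (Novozym 435), hexane, 25 °C, to about 55% conversion
Reagents that add atoms: none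
Why: Lipase-catalysed kinetic resolution of a secondary propargylic alcohol — by Kazlauskas' rule (ethynyl as the medium group, propenyl as the large group) the (S)-alcohol is acetylated and the (R)-alcohol is recovered unreacted in high ee.

**Step 6**
Reactants: 7 (3R,4E)-hex-4-en-1-yn-3-ol
Product: 8 (3R,4E)-hex-4-en-1-yn-3-yl 2,2-dimethylpropanoate
Conditions: t-BuCOCl, pyridine, DMAP (cat.), CH2Cl2, 0 to 25 °C
Reagents that add atoms: pivaloyl chloride, CC(C)(C)C(=O)Cl
Why: Esterification with retention at the carbinol carbon gives the pivalate, which has no α-hydrogen and therefore tolerates the amide base of step 7.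

**Step 7**
Reactants: 4 [(1R)-4-oxo-1-(triethylsilyloxy)cyclopent-2-en-1-yl]methyl acetate; 8 (3R,4E)-hex-4-en-1-yn-3-yl 2,2-dimethylpropanoate
Product: 12 [(1R,2S)-2-[(3R,4E)-3-(2,2-dimethylpropanoyloxy)hex-4-en-1-yn-1-yl]-4-oxo-1-(triethylsilyloxy)cyclopentyl]methyl acetate, via lithium acetylide 9 (not isolated), via alkynylzinc bromide 10 (not isolated), via trimethylsilyl enol ether 11 (not isolated)
Conditions: 8, LiN(i-Pr)2, THF, –78 °C; ZnBr2, –78 to 0 °C; then 4, Me3SiOTf, THF–Et2O, –40 °C; citric acid (aq) work-up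
Reagents that add atoms: none
Why: Silyl-triflate-promoted conjugate alkynylation of a cyclic enone with an alkynylzinc reagent — the slim acetylide attacks the β-carbon next to the quaternary centre anti to the bulky OSiEt3 group (anti to the allylic C–O bond), which sets the new ring-A centre (2S) cis to CH2OAc, and mild acid cleaves only the silyl enol ether.

**Step 8**
Reactants: 12 [(1R,2S)-2-[(3R,4E)-3-(2,2-dimethylpropanoyloxy)hex-4-en-1-yn-1-yl]-4-oxo-1-(triethylsilyloxy)cyclopentyl]methyl acetate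
Product: 14 [(1R,2S)-2-[(1S,5R)-5-methyl-2-oxocyclopent-3-en-1-yl]-4-oxo-1-(triethylsilyloxy)cyclopentyl]methyl acetate, via cyclopentadienyl pivalate 13 (not isolated)
Conditions: Ph3PAuCl (5 mol%), AgSbF6 (5 mol%), MeCN, H2O (2 equiv), –20 to 0 °C
Reagents that add atoms: none
Why: Gold-catalysed Rautenstrauch rearrangement — 1,2-migration of the pivalate on the gold-activated alkyne and conrotatory closure onto the E-propenyl group build ring B with the propargylic centre passing its chirality to the methyl-bearing carbon (5R), and water then cleaves the dienyl pivalate with protonation of the enol carbon from the face opposite the neighbouring methyl group, giving the cis (1S) ketone under kinetic control.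

**Step 9**
Reactants: 15 1-bromo-3-methylbut-2-ene
Product: 16 6-methylhept-5-en-2-yne
Conditions: CH3C≡CMgBr, CuBr·SMe2 (5 mol%), THF, 0 to 25 °C
Reagents that add atoms: 1-propynylmagnesium bromide, CC#C[Mg]Br
Why: Copper-catalysed SN2 coupling of an alkynyl Grignard reagent with the primary allylic bromide gives the skipped enyne.

**Step 10**
Reactants: 16 6-methylhept-5-en-2-yne
Product: 18 (2E)-2-iodo-6-methylhepta-2,5-diene, via alkenylzirconocene chloride 17 (not isolated)
Conditions: Cp2Zr(H)Cl (1.5 equiv), THF, 25 to 40 °C; then I2, 0 °C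
Reagents that add atoms: iodine, II
Why: Hydrozirconation–iodination — syn addition of Zr–H places zirconium on the methyl-bearing alkyne carbon (excess reagent equilibrates the regioisomers toward it and leaves the trisubstituted alkene alone) and iodinolysis with retention gives the E-alkenyl iodide.

**Step 11**
Reactants: 14 [(1R,2S)-2-[(1S,5R)-5-methyl-2-oxocyclopent-3-en-1-yl]-4-oxo-1-(triethylsilyloxy)cyclopentyl]methyl acetate; 18 (2E)-2-iodo-6-methylhepta-2,5-diene
Product: 22 [(1R,2S,4S)-4-(methoxycarbonyloxy)-4-[(2E)-6-methylhepta-2,5-dien-2-yl]-2-[(1S,5R)-5-methyl-2-oxocyclopent-3-en-1-yl]-1-(triethylsilyloxy)cyclopentyl]methyl acetate, via alkenyllithium 19 (not isolated), via alkenylcerium dichloride 20 (not isolated), via cerium alkoxide 21 (not isolated)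
Conditions: 18, t-BuLi (2 equiv), Et2O, –78 °C; CeCl3, THF, –78 °C; then 14, –78 °C; then ClCO2Me, DMAP, –78 to 0 °C
Reagents that add atoms: methyl chloroformate, COC(=O)Cl
Why: Iodine–lithium exchange with retention, transmetalation to the weakly basic organocerium reagent and 1,2-addition to the unconjugated cyclopentanone (faster than to the conjugated ring-B ketone or the esters) from the face opposite the ring-B substituent and the pseudo-axial CH2OAc group give the tertiary alkoxide, which is trapped in the flask as the allylic methyl carbonate (4S).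

**Step 12**
Reactants: 22 [(1R,2S,4S)-4-(methoxycarbonyloxy)-4-[(2E)-6-methylhepta-2,5-dien-2-yl]-2-[(1S,5R)-5-methyl-2-oxocyclopent-3-en-1-yl]-1-(triethylsilyloxy)cyclopentyl]methyl acetate
Product: 23 [(1R,2S,4S)-4-[(2E)-6-methylhepta-2,5-dien-2-yl]-2-[(1S,5R)-5-methyl-2-oxocyclopent-3-en-1-yl]-1-(triethylsilyloxy)cyclopentyl]methyl acetate
Conditions: Pd(OAc)2 (5 mol%), Bu3P (5 mol%), HCO2H, Et3N, THF, 25 °C
Reagents that add atoms: none
Why: Tsuji–Mandai hydrogenolysis — zerovalent palladium ionizes the tertiary allylic carbonate with inversion, formate gives a palladium hydride, and hydride passes from the metal to the more substituted allyl terminus, so the hydrogen enters on the face the alkenyl group occupied in 22 and the E-trisubstituted side chain ends up cis to ring B and CH2OAc (4S).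

**Step 13**
Reactants: 23 [(1R,2S,4S)-4-[(2E)-6-methylhepta-2,5-dien-2-yl]-2-[(1S,5R)-5-methyl-2-oxocyclopent-3-en-1-yl]-1-(triethylsilyloxy)cyclopentyl]methyl acetate
Product: 24 [(1R,2S,4S)-1-hydroxy-4-[(2E)-6-methylhepta-2,5-dien-2-yl]-2-[(1S,5R)-5-methyl-2-oxocyclopent-3-en-1-yl]cyclopentyl]methyl acetate
Conditions: HF·pyridine, pyridine, THF, 0 °C
Reagents that add atoms: none
Why: Fluoride-mediated desilylation frees the tertiary alcohol under buffered conditions that leave the acetate and the epimerizable cis centre next to the ring-B ketone untouched.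

**Step 14**
Reactants: 24 [(1R,2S,4S)-1-hydroxy-4-[(2E)-6-methylhepta-2,5-dien-2-yl]-2-[(1S,5R)-5-methyl-2-oxocyclopent-3-en-1-yl]cyclopentyl]methyl acetate
Product: 25 [(1R,2S,4S)-4-[(2E,4E)-6-hydroperoxy-6-methylhepta-2,4-dien-2-yl]-1-hydroxy-2-[(1S,5R)-5-methyl-2-oxocyclopent-3-en-1-yl]cyclopentyl]methyl acetate
Conditions: O2, tetraphenylporphyrin (1 mol%), visible light, CH2Cl2, –30 °C, stopped at about 70% conversion
Reagents that add atoms: dioxygen, O=O
Why: Schenck ene reaction — singlet oxygen attacks the terminal, least hindered trisubstituted alkene, takes the doubly allylic hydrogen and delivers the tertiary hydroperoxide with a new E-alkene in conjugation, the regioisomeric hydroperoxides (expected in substantial amount) being removed by chromatography.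

**Compound list**
1 | 2,5-bis(hydroxymethyl)furan | OCc1ccc(CO)o1 | starting material
2 | 4-hydroxy-4-(hydroxymethyl)cyclopent-2-en-1-one (racemic) | OCC1(O)CC(=O)C=C1 | intermediate
3 | [(1R)-1-hydroxy-4-oxocyclopent-2-en-1-yl]methyl acetate | CC(=O)OC[C@@]1(O)CC(=O)C=C1 | intermediate
4 | [(1R)-4-oxo-1-(triethylsilyloxy)cyclopent-2-en-1-yl]methyl acetate | CC(=O)OC[C@@]1(O[Si](CC)(CC)CC)CC(=O)C=C1 | intermediate
5 | (E)-but-2-enal | C/C=C/C=O | starting material
6 | (E)-hex-4-en-1-yn-3-ol (racemic) | C#CC(O)/C=C/C | intermediate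
7 | (3R,4E)-hex-4-en-1-yn-3-ol | C#C[C@H](O)/C=C/C | intermediate
8 | (3R,4E)-hex-4-en-1-yn-3-yl 2,2-dimethylpropanoate | C#C[C@H](OC(=O)C(C)(C)C)/C=C/C | intermediate
9 | [(3R,4E)-3-(2,2-dimethylpropanoyloxy)hex-4-en-1-yn-1-yl]lithium | [Li]C#C[C@H](OC(=O)C(C)(C)C)/C=C/C | intermediate (not isolated)
10 | bromo[(3R,4E)-3-(2,2-dimethylpropanoyloxy)hex-4-en-1-yn-1-yl]zinc | Br[Zn]C#C[C@H](OC(=O)C(C)(C)C)/C=C/C | intermediate (not isolated)
11 | [(1R,2S)-2-[(3R,4E)-3-(2,2-dimethylpropanoyloxy)hex-4-en-1-yn-1-yl]-1-(triethylsilyloxy)-4-(trimethylsilyloxy)cyclopent-3-en-1-yl]methyl acetate | CC(=O)OC[C@@]1(O[Si](CC)(CC)CC)CC(O[Si](C)(C)C)=C[C@H]1C#C[C@H](OC(=O)C(C)(C)C)/C=C/C | intermediate (not isolated)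
12 | [(1R,2S)-2-[(3R,4E)-3-(2,2-dimethylpropanoyloxy)hex-4-en-1-yn-1-yl]-4-oxo-1-(triethylsilyloxy)cyclopentyl]methyl acetate | CC(=O)OC[C@@]1(O[Si](CC)(CC)CC)CC(=O)C[C@H]1C#C[C@H](OC(=O)C(C)(C)C)/C=C/C | intermediate
13 | (3R)-2-[(1S,2R)-2-(acetoxymethyl)-4-oxo-2-(triethylsilyloxy)cyclopentyl]-3-methylcyclopenta-1,4-dien-1-yl 2,2-dimethylpropanoate | CC(=O)OC[C@@]1(O[Si](CC)(CC)CC)CC(=O)C[C@H]1C2=C(OC(=O)C(C)(C)C)C=C[C@H]2C | intermediate (not isolated)
14 | [(1R,2S)-2-[(1S,5R)-5-methyl-2-oxocyclopent-3-en-1-yl]-4-oxo-1-(triethylsilyloxy)cyclopentyl]methyl acetate | CC(=O)OC[C@@]1(O[Si](CC)(CC)CC)CC(=O)C[C@H]1[C@H]1C(=O)C=C[C@H]1C | intermediate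
15 | 1-bromo-3-methylbut-2-ene | CC(C)=CCBr | starting material
16 | 6-methylhept-5-en-2-yne | CC#CCC=C(C)C | intermediate
17 | chlorobis(cyclopentadienyl)[(2E)-6-methylhepta-2,5-dien-2-yl]zirconium (cyclopentadienyl rings drawn σ-bonded) | C/C(=C\CC=C(C)C)[Zr](Cl)(C1C=CC=C1)C1C=CC=C1 | intermediate (not isolated)
18 | (2E)-2-iodo-6-methylhepta-2,5-diene | C/C(I)=C\CC=C(C)C | intermediate
19 | [(2Z)-6-methylhepta-2,5-dien-2-yl]lithium | C/C([Li])=C\CC=C(C)C | intermediate (not isolated)
20 | dichloro[(2E)-6-methylhepta-2,5-dien-2-yl]cerium | C/C([Ce](Cl)Cl)=C\CC=C(C)C | intermediate (not isolated)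
21 | dichlorocerium alkoxide of [(1R,2S,4S)-4-hydroxy-4-[(2E)-6-methylhepta-2,5-dien-2-yl]-2-[(1S,5R)-5-methyl-2-oxocyclopent-3-en-1-yl]-1-(triethylsilyloxy)cyclopentyl]methyl acetate | CC(=O)OC[C@@]1(O[Si](CC)(CC)CC)C[C@](O[Ce](Cl)Cl)(/C(C)=C/CC=C(C)C)C[C@H]1[C@H]1C(=O)C=C[C@H]1C | intermediate (not isolated)
22 | [(1R,2S,4S)-4-(methoxycarbonyloxy)-4-[(2E)-6-methylhepta-2,5-dien-2-yl]-2-[(1S,5R)-5-methyl-2-oxocyclopent-3-en-1-yl]-1-(triethylsilyloxy)cyclopentyl]methyl acetate | CC(=O)OC[C@@]1(O[Si](CC)(CC)CC)C[C@](OC(=O)OC)(/C(C)=C/CC=C(C)C)C[C@H]1[C@H]1C(=O)C=C[C@H]1C | intermediate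
23 | [(1R,2S,4S)-4-[(2E)-6-methylhepta-2,5-dien-2-yl]-2-[(1S,5R)-5-methyl-2-oxocyclopent-3-en-1-yl]-1-(triethylsilyloxy)cyclopentyl]methyl acetate | CC(=O)OC[C@@]1(O[Si](CC)(CC)CC)C[C@@H](/C(C)=C/CC=C(C)C)C[C@H]1[C@H]1C(=O)C=C[C@H]1C | intermediate
24 | [(1R,2S,4S)-1-hydroxy-4-[(2E)-6-methylhepta-2,5-dien-2-yl]-2-[(1S,5R)-5-methyl-2-oxocyclopent-3-en-1-yl]cyclopentyl]methyl acetate | CC(=O)OC[C@@]1(O)C[C@@H](/C(C)=C/CC=C(C)C)C[C@H]1[C@H]1C(=O)C=C[C@H]1C | intermediate
25 | [(1R,2S,4S)-4-[(2E,4E)-6-hydroperoxy-6-methylhepta-2,4-dien-2-yl]-1-hydroxy-2-[(1S,5R)-5-methyl-2-oxocyclopent-3-en-1-yl]cyclopentyl]methyl acetate | CC(=O)OC[C@@]1(O)C[C@@H](/C(C)=C/C=C/C(C)(C)OO)C[C@H]1[C@H]1C(=O)C=C[C@H]1C | target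

**Step count**
Total: 14 steps. Longest linear sequence: 9 steps (1 to 25 through steps 1, 2, 3, 7, 8, 11, 12, 13 and 14).

**Three steps most likely to fail**

Step 8 (gold rearrangement on an internal alkyne; risks are a competing 1,3-acyloxy shift and erosion of the cis ketone). The fallback sets out from 4 and 8 and comes back at 14. The Rautenstrauch rearrangement is run on the terminal alkyne 8 itself, where it is best precedented, giving (4S)-4-methylcyclopent-2-en-1-one F4. Soft enolization (Me3SiOTf, Et3N) gives (5R)-5-methyl-2-(trimethylsilyloxy)cyclopenta-1,3-diene F5. Me3SiOTf-catalysed Mukaiyama–Michael addition of F5 to 4 at –78 °C gives the adduct with the new bond trans to the methyl group, [(1R,2S)-2-[(1R,5R)-5-methyl-2-oxocyclopent-3-en-1-yl]-1-(triethylsilyloxy)-4-(trimethylsilyloxy)cyclopent-3-en-1-yl]methyl acetate F6. A second silylation (Me3SiOTf, Et3N) gives the dienol ether [(1R,2S)-2-[(5R)-5-methyl-2-(trimethylsilyloxy)cyclopenta-1,3-dien-1-yl]-1-(triethylsilyloxy)-4-(trimethylsilyloxy)cyclopent-3-en-1-yl]methyl acetate F7. Protonation at –78 °C (Bu4NF, AcOH, THF) from the face opposite the methyl group then gives 14.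

Step 7 (addition to a β-carbon next to a quaternary centre; facial selectivity rests on the silyl ether alone). The fallback sets out from 4 and comes back at 12, and delivers the alkyne from the neighbouring oxygen instead. Methanolysis of 4 (K2CO3, MeOH, 0 °C) frees the primary alcohol to give (4R)-4-(hydroxymethyl)-4-(triethylsilyloxy)cyclopent-2-en-1-one F1. The lithium acetylide 9 is converted with Me2AlCl into dimethyl[(3R,4E)-3-(2,2-dimethylpropanoyloxy)hex-4-en-1-yn-1-yl]aluminium F2. F2 forms an aluminium alkoxide with F1 and transfers the alkynyl group within the complex to the face of the CH2O arm, giving (3S,4R)-3-[(3R,4E)-3-(2,2-dimethylpropanoyloxy)hex-4-en-1-yn-1-yl]-4-(hydroxymethyl)-4-(triethylsilyloxy)cyclopentan-1-one F3. Acetylation (Ac2O, pyridine) returns to 12.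

Step 11 (the organocerium reagent must choose the saturated ketone over the ring-B ketone). The fallback sets out from 12 and comes back at 23, and installs the side chain before ring B exists. Addition of 20 to 12 and trapping with methyl chloroformate give the carbonate [(1R,2S,4S)-2-[(3R,4E)-3-(2,2-dimethylpropanoyloxy)hex-4-en-1-yn-1-yl]-4-(methoxycarbonyloxy)-4-[(2E)-6-methylhepta-2,5-dien-2-yl]-1-(triethylsilyloxy)cyclopentyl]methyl acetate F8. Palladium/formate hydrogenolysis under the conditions of step 12 (the tertiary carbonate ionizes far faster than the pivalate) gives [(1R,2S,4S)-2-[(3R,4E)-3-(2,2-dimethylpropanoyloxy)hex-4-en-1-yn-1-yl]-4-[(2E)-6-methylhepta-2,5-dien-2-yl]-1-(triethylsilyloxy)cyclopentyl]methyl acetate F9. The gold-catalysed rearrangement under the conditions of step 8 then leads to 23. Facial control in the addition is weaker here because the alkynyl group is slimmer than ring B.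

**Further compounds**
F1 | step 7 | (4R)-4-(hydroxymethyl)-4-(triethylsilyloxy)cyclopent-2-en-1-one | OC[C@@]1(O[Si](CC)(CC)CC)CC(=O)C=C1
F2 | step 7 | dimethyl[(3R,4E)-3-(2,2-dimethylpropanoyloxy)hex-4-en-1-yn-1-yl]aluminium | C[Al](C)C#C[C@H](OC(=O)C(C)(C)C)/C=C/C
F3 | step 7 | (3S,4R)-3-[(3R,4E)-3-(2,2-dimethylpropanoyloxy)hex-4-en-1-yn-1-yl]-4-(hydroxymethyl)-4-(triethylsilyloxy)cyclopentan-1-one | OC[C@@]1(O[Si](CC)(CC)CC)CC(=O)C[C@H]1C#C[C@H](OC(=O)C(C)(C)C)/C=C/C
F4 | step 8 | (4S)-4-methylcyclopent-2-en-1-one | C[C@H]1CC(=O)C=C1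
F5 | step 8 | (5R)-5-methyl-2-(trimethylsilyloxy)cyclopenta-1,3-diene | C[C@@H]1C=CC(O[Si](C)(C)C)=C1
F6 | step 8 | [(1R,2S)-2-[(1R,5R)-5-methyl-2-oxocyclopent-3-en-1-yl]-1-(triethylsilyloxy)-4-(trimethylsilyloxy)cyclopent-3-en-1-yl]methyl acetate | CC(=O)OC[C@@]1(O[Si](CC)(CC)CC)CC(O[Si](C)(C)C)=C[C@H]1[C@@H]1C(=O)C=C[C@H]1C
F7 | step 8 | [(1R,2S)-2-[(5R)-5-methyl-2-(trimethylsilyloxy)cyclopenta-1,3-dien-1-yl]-1-(triethylsilyloxy)-4-(trimethylsilyloxy)cyclopent-3-en-1-yl]methyl acetate | CC(=O)OC[C@@]1(O[Si](CC)(CC)CC)CC(O[Si](C)(C)C)=C[C@H]1C2=C(O[Si](C)(C)C)C=C[C@H]2C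
F8 | step 11 | [(1R,2S,4S)-2-[(3R,4E)-3-(2,2-dimethylpropanoyloxy)hex-4-en-1-yn-1-yl]-4-(methoxycarbonyloxy)-4-[(2E)-6-methylhepta-2,5-dien-2-yl]-1-(triethylsilyloxy)cyclopentyl]methyl acetate | CC(=O)OC[C@@]1(O[Si](CC)(CC)CC)C[C@](OC(=O)OC)(/C(C)=C/CC=C(C)C)C[C@H]1C#C[C@H](OC(=O)C(C)(C)C)/C=C/C
F9 | step 11 | [(1R,2S,4S)-2-[(3R,4E)-3-(2,2-dimethylpropanoyloxy)hex-4-en-1-yn-1-yl]-4-[(2E)-6-methylhepta-2,5-dien-2-yl]-1-(triethylsilyloxy)cyclopentyl]methyl acetate | CC(=O)OC[C@@]1(O[Si](CC)(CC)CC)C[C@@H](/C(C)=C/CC=C(C)C)C[C@H]1C#C[C@H](OC(=O)C(C)(C)C)/C=C/C
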